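Target was made in Tuesday's run at a smaller fraction of its charge per minute than in Friday's, the chair reported: Friday's reading was 35% at 6.00 min, Tuesday's 15% at 5.00 min. That fraction per minute fell by a factor of 1.94 while the substrate charge rose by 2.25.

| setting | Friday's | Tuesday's | flask |
|---|---|---|---|
| substrate | 0.80 M | 1.8 M | 1.2 M |
| free catalyst | 7.8 mM | 7.8 mM | 7.8 mM |
| impurity | 2.1 mM | 2.1 mM | 2.1 mM |
| remark | run made earlier | run made earlier |  |

- Friday's (time / min: target / %, substrate / %): 6.00: 35, 67; 12.0: 67, 32; 20.0: 90, 8; 25.0: 98, 3; 30.0: 99, 3
- Tuesday's (time / min: target / %, substrate / %): 2.50: 8, 91; 5.00: 15, 84; 8.00: 26, 73; 15.0: 45, 57; 30.0: 78, 18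

(standard deviation of a reading: 1.5 percentage points)

- the analysis behind the earlier runs scatters by 1.5 percentage points, standard deviation
- no earlier run changes the charge of free catalyst; that part of a forecast is a guess

* factor on the rate of making target when 5.0% of the substrate are converted if free catalyst is charged twice over
* factor on the rate when 5.0% of the substrate are converted if free catalyst is charged at 80 mM instead

The chair concluded from these readings that the early rate follows the catalyst rather than the substrate. The second chemist objected that no earlier run varies free catalyst, and that the impurity might remove catalyst one for one.

Taking the minutes, I wrote the balance of the reagent charged in the smaller amount. The impurity stands below free catalyst, so on that assumption it is the limiting reagent of the loss, and what keeps working is 73.1% of the catalyst charge. I call this the working share, one minus the impurity charge over the catalyst charge.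

At 5.0% conversion the substrate stands at 95.0% of its charge, so I held the rate per working catalyst unchanged. A doubled charge of catalyst, with the impurity charge unchanged, then gives one plus the working share, over the working share: 2.37. A charge of 80 mM gives 13.7.

The forecast stands lower on both, at 2.2 (range 1.5 to 2.6) and 11.5 (range 3.5 to 15), and says: “I lean between first order and poisoning, with a wide low tail”.

The simulation gives 2.33 and 10.5, each within the forecast's range, and my 13.7 stands above the second.

    substrate + free catalyst → catalyst intermediate (k = 0.990 M⁻¹ s⁻¹)
    catalyst intermediate ⇌ free catalyst + target (K = 29.0 M, k = 0.170 s⁻¹)
    free catalyst + impurity → spent catalyst (k = 49.0 M⁻¹ s⁻¹)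

In the flask at 11.7 min, free catalyst has a half-life of 1.1 s by its conversion with substrate, shorter than the 0.068 min forward half-life of catalyst intermediate. At 15.0 min, with impurity at 0%, the flask's resting state, catalyst intermediate, holds 53.9% of the catalyst charged, free catalyst 19.2%, together the working share of 73.1%, and spent catalyst the other 26.9%.

The earlier runs and the new flask stem from a simulated flask on assumed constants, noise included.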